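Readings and results come from a simulation for substances that don't exist; noise was put on by code.

A small charge of Q carries a large charge of J here, so ask how many J one Q can turn over.

common to all: G 140 mM (held)

| flask | J | Q | remark | time |
|---|---|---|---|---|
| elm | 0.65 M | 0.12 mol% | run made earlier |  |
| ash | 1.4 M | 0.12 mol% | run made earlier |  |
| oak | 3 M | 0.31 mol% | run made earlier |  |
| red | 3.0 M | 0.12 mol% |  | 20 h |
| grey | 1.0 M | 0.5 mol% |  | 20 h |
| ochre | 0.80 M | 0.5 mol% |  | 20 h |
| violet | 1.0 M | 0.4 mol% |  | 20 h |
| teal | 3.0 M | 0.25 mol% |  | 20 h |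

| run | time / h | L / % | J / % |
|---|---|---|---|
| elm | 2.50 | 9.6 | 92.7 |
| elm | 8.00 | 20.4 | 80.6 |
| elm | 12.0 | 23.3 | 78.1 |
| elm | 20.0 | 28.6 | 71.3 |
| ash | 5.00 | 16.7 | 82.4 |
| ash | 10.0 | 26.2 | 72.9 |
| ash | 15.0 | 32.2 | 68.6 |
| ash | 20.0 | 37.3 | 63.1 |
| oak | 5.00 | 49.3 | 52.5 |
| oak | 10.0 | 77.0 | 27.1 |
| oak | 15.0 | 86.4 | 15.0 |
| oak | 20.0 | 90.3 | 7.6 |

(readings scatter by 1 percentage point)

- what was read earlier has a scatter of 1 percentage point, one standard deviation
- at the start none of G is in solution
- a reading or a percentage of L counts all its forms, free or not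

1. ranking by amount of L, in percent of the J charged, from high to low, at 20 h (red / grey / ochre / violet / teal)
2. the amount of L, in percent of the J charged of the flask you put first, at 20 h
3. the amount of L, in percent of the J charged of the flask you put last, at 20 h

Start with ash: it makes 16.7% of L in the first 5.00 h, but 5.1 percentage points in the last stretch of that length, which opens with 68.6% of J on hand. So either Q is being lost or L holds it back.

Let the rate per Q saturate in J (Michaelis-Menten form) with constant K, and integrate it. With x the fraction of J left, m the loading and κ equal to K over the starting J, this gives κ ln(1/x) + 1 − x = mF. Here F, the capacity, is the turnovers that one charged Q delivers by 20 h, at this held G, when saturated in J, and mF is the flask's budget in charges of J.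

Write this for elm and ash at 20 h and solve the pair: these scattered readings give K near 0.428 M and F near 425.

Now test it on oak: its last J reading gives F near 417, with L read at 2.71 M against 0.522 M in ash. Read the slowing as loss of Q at one pace in these flasks, then, and carry F forward.

The budgets are 2.12 for grey and ochre, 1.70 for violet, 1.06 for teal and 0.510 for red.

Solve by repeated substitution. My L comes to 93.7% for grey, 89.8% for ochre, 85.4% for violet and 42.8% for red.

For teal a test serves: leaving 16.7% of its J costs 1.09, over its budget, so I put teal's J left above violet's. Its budget stands above red's on the same starting J, so I put teal's L above red's.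

The forecast gives the same order, grey > ochre > violet > teal > red, with 93% (89% to 96%) for grey and 43% (39% to 47%) for red: "Rate follows saturation in J".

The flasks give grey > ochre > violet > teal > red, with grey at 93.7% and red at 41.5%.

    Z + Q → X (k = 2.13 × 10⁻⁴ M⁻¹ s⁻¹)
    J + Z + Q → L + Q, rate k2*[J]*[Z]*[Q]/(1 + ([J]/sat2)) (0.391 M, k = 0.250 M⁻² s⁻¹)
    G ⇌ Z, rate k3*(csat - [Z]) (kL = 0.0107 s⁻¹)
    E ⇌ L, rate k4*(cs4 - [L]) while solid is left; crystals form when [L] > cs4 (solubility = 1.90 M, k = 0.00119 s⁻¹)

At 20 h, grey and red hold 11.9% and 12.0% of their Q, the rest being X. Put grey's J left, 6.26%, into the integrated rate: F comes out at 425. Now take a flask like grey with 0.85 mol% of Q: its budget is 3.61, which leaves 0.225% of J by the integrated rate, and that flask holds 0.20%.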